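**Plan**

- The retrosynthesis first cuts both C(=O)–CH2 bonds of the two butanoyl groups at once. Each ketone carbon sits on a ring carbon next to a free OH (C2–OH and C6–OH of ring A, the trihydroxy ring, counted from the acyl carbon; C6'–OH of ring B, the methoxy ring, counted from the bridge carbon), so each is the hydroacylation retron of a salicylaldehyde plus propene.
- The bis-salicylaldehyde is then cut at the bond between the bridging CH2 and ring A (ring B quinone methide plus formyl-methylphloroglucinol), then at the ring B formyl C–C bond, the benzylic C–N bond, the O–CH3 bond and the first formyl C–C bond.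
- Forward: both rings are bought as 2-methylphloroglucinol and no ring is formed. The order is formylation, para-O-methylation, CHO to CH2NMe2, formylation of ring B, methylene bridging, then two-fold chain extension with propene.
- The target has no stereocentre and no stereogenic double bond, so no stereochemistry has to be set.

Key step: step 6

Remark: the five free phenols of the bis-aldehyde are carried unprotected through the rhodium step, on the assumption that the ortho-phenoxide/formyl chelate outcompetes other phenoxide binding modes.

**Route**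

Step 1
Reactants: 1 2-methylphloroglucinol (2-methylbenzene-1,3,5-triol)
Product: 3 2,4,6-trihydroxy-3-methylbenzaldehyde, via aryl iminium chloride 2 (not isolated)
Conditions: POCl3, DMF, EtOAc, 0 °C to rt; then H2O, 50 °C
Reagents that add atoms: N,N-dimethylformamide, CN(C)C=O; water, O
Why: Vilsmeier–Haack formylation at one of the two equivalent free ring carbons; the iminium salt 2 deactivates the ring against a second attack and water releases the aldehyde.

Step 2
Reactants: 3 2,4,6-trihydroxy-3-methylbenzaldehyde
Product: 4 2,6-dihydroxy-4-methoxy-3-methylbenzaldehyde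
Conditions: Me2SO4 (1.0 equiv), K2CO3 (1.0 equiv), acetone, 0 °C to rt
Reagents that add atoms: dimethyl sulfate, COS(=O)(=O)OC
Why: Williamson-type O-methylation of the most acidic phenol; the 4-OH para to the formyl group is the vinylogous-acid site and is not hydrogen-bonded to the carbonyl, so one equivalent of base and dimethyl sulfate should alkylate it ahead of the two chelated ortho hydroxyls.

Step 3
Reactants: 4 2,6-dihydroxy-4-methoxy-3-methylbenzaldehyde
Product: 6 2-[(dimethylamino)methyl]-5-methoxy-4-methylbenzene-1,3-diol, via iminium acetate 5 (not isolated)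
Conditions: Me2NH (2 M in THF), AcOH, NaBH(OAc)3, THF, rt
Reagents that add atoms: dimethylamine, CNC
Why: reductive amination of a salicylaldehyde; dimethylamine condenses to iminium ion 5, which NaBH(OAc)3 reduces at room temperature, below the temperature at which the resulting Mannich base loses amine.

Step 4
Reactants: 6 2-[(dimethylamino)methyl]-5-methoxy-4-methylbenzene-1,3-diol
Product: 8 3-[(dimethylamino)methyl]-2,4-dihydroxy-6-methoxy-5-methylbenzaldehyde, via iminium dichloride 7 (not isolated)
Conditions: HCl (1.0 equiv, dioxane); then POCl3, DMF, MeCN, 0 °C to rt; then H2O, 40 °C; pH 7 work-up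
Reagents that add atoms: N,N-dimethylformamide, CN(C)C=O; water, O
Why: Vilsmeier–Haack formylation at the only unsubstituted ring carbon (between OMe and OH), with the benzylic amine held as its ammonium salt so that N-formylation and amine loss should not interfere.

Step 5
Reactants: 8 3-[(dimethylamino)methyl]-2,4-dihydroxy-6-methoxy-5-methylbenzaldehyde; 3 2,4,6-trihydroxy-3-methylbenzaldehyde (1.2 equiv)
Product: 10 3-[(3-formyl-2,6-dihydroxy-4-methoxy-5-methylphenyl)methyl]-2,4,6-trihydroxy-5-methylbenzaldehyde, via ortho-quinone methide 9 (not isolated)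
Conditions: 1,4-dioxane, 90 °C, N2 sweep; then 1 M HCl work-up
Reagents that add atoms: none
Why: thermal retro-Mannich loss of dimethylamine gives ortho-quinone methide 9, and the phenoxide of 3 adds through its single free ring carbon (Michael addition, the classical way to methylene-bridged acylphloroglucinols); neither partner has a second free ring position, so over-alkylation and self-condensation are structurally excluded.

Step 6
Reactants: 10 3-[(3-formyl-2,6-dihydroxy-4-methoxy-5-methylphenyl)methyl]-2,4,6-trihydroxy-5-methylbenzaldehyde; 11 propene (excess, two equivalents consumed)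
Product: 14 1-[3-[(3-butanoyl-2,6-dihydroxy-4-methoxy-5-methylphenyl)methyl]-2,4,6-trihydroxy-5-methylphenyl]butan-1-one (the target CNP0183860.0), via ring A monoketone 12 (not isolated), via ring B monoketone 13 (not isolated)
Conditions: [Rh(cod)(OMe)]2 (5 mol%), BINOL-derived N,N-bis(1-phenylethyl)phosphoramidite (20 mol%), K3PO4 (20 mol%), propene (6 bar), THF, 70 °C, autoclave
Reagents that add atoms: none
Why: The phenoxide ortho to each formyl group binds monovalent rhodium, which inserts into the formyl C–H bond to give a five-membered O,C-chelated acyl hydride of trivalent rhodium. Propene inserts into the Rh–H bond with the metal on the terminal carbon, and C–C reductive elimination releases the n-propyl ketone and monovalent rhodium; the cycle runs once at each formyl group, through 12 or 13. The closest known reaction type is the chelation-assisted rhodium-catalysed intermolecular hydroacylation of unactivated terminal alkenes by salicylaldehydes. No ring is closed and no stereocentre is formed; only the two C(=O)–CH2 bonds are made. The step needs linear over branched insertion and hydroacylation over decarbonylation: the bulky phosphoramidite on the crowded chelate should favour the terminal alkyl, and the phenoxide chelate should hold the acyl group against CO extrusion. Each formyl group has the required ortho hydroxyl (two in ring A, one in ring B beside the methoxy group), and the non-acidic medium should leave the diarylmethane bridge unscrambled.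

**Compound list**

1 | 2-methylphloroglucinol (2-methylbenzene-1,3,5-triol) | Cc1c(O)cc(O)cc1O | starting material
2 | N-[(2,4,6-trihydroxy-3-methylphenyl)methylidene]-N-methylmethanaminium chloride | C[N+](C)=Cc1c(O)cc(O)c(C)c1O.[Cl-] | intermediate
3 | 2,4,6-trihydroxy-3-methylbenzaldehyde | Cc1c(O)cc(O)c(C=O)c1O | intermediate
4 | 2,6-dihydroxy-4-methoxy-3-methylbenzaldehyde | COc1cc(O)c(C=O)c(O)c1C | intermediate
5 | N-[(2,6-dihydroxy-4-methoxy-3-methylphenyl)methylidene]-N-methylmethanaminium acetate | C[N+](C)=Cc1c(O)cc(OC)c(C)c1O.CC(=O)[O-] | intermediate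
6 | 2-[(dimethylamino)methyl]-5-methoxy-4-methylbenzene-1,3-diol | CN(C)Cc1c(O)cc(OC)c(C)c1O | intermediate
7 | N-[[3-[(dimethylazaniumyl)methyl]-2,4-dihydroxy-6-methoxy-5-methylphenyl]methylidene]-N-methylmethanaminium dichloride | C[N+](C)=Cc1c(O)c(C[NH+](C)C)c(O)c(C)c1OC.[Cl-].[Cl-] | intermediate
8 | 3-[(dimethylamino)methyl]-2,4-dihydroxy-6-methoxy-5-methylbenzaldehyde | CN(C)Cc1c(O)c(C)c(OC)c(C=O)c1O | intermediate
9 | 2-hydroxy-6-methoxy-5-methyl-3-methylidene-4-oxocyclohexa-1,5-diene-1-carbaldehyde (ortho-quinone methide) | C=C1C(=O)C(C)=C(OC)C(C=O)=C1O | intermediate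
10 | 3-[(3-formyl-2,6-dihydroxy-4-methoxy-5-methylphenyl)methyl]-2,4,6-trihydroxy-5-methylbenzaldehyde | O=Cc1c(O)c(C)c(O)c(Cc2c(O)c(C)c(OC)c(C=O)c2O)c1O | intermediate
11 | propene | C=CC | starting material
12 | 3-[(3-butanoyl-2,4,6-trihydroxy-5-methylphenyl)methyl]-2,4-dihydroxy-6-methoxy-5-methylbenzaldehyde (ring A monoketone) | CCCC(=O)c1c(O)c(C)c(O)c(Cc2c(O)c(C)c(OC)c(C=O)c2O)c1O | intermediate
13 | 3-[(3-butanoyl-2,6-dihydroxy-4-methoxy-5-methylphenyl)methyl]-2,4,6-trihydroxy-5-methylbenzaldehyde (ring B monoketone) | O=Cc1c(O)c(C)c(O)c(Cc2c(O)c(C)c(OC)c(C(=O)CCC)c2O)c1O | intermediate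
14 | 1-[3-[(3-butanoyl-2,6-dihydroxy-4-methoxy-5-methylphenyl)methyl]-2,4,6-trihydroxy-5-methylphenyl]butan-1-one (CNP0183860.0) | CCCC(=O)c1c(O)c(C)c(O)c(Cc2c(O)c(C)c(OC)c(C(=O)CCC)c2O)c1O | target

**Step count and risks**

Total step count: 6. Longest linear sequence: 6 steps (1 → 3 → 4 → 6 → 8 → 10 → 14); compound 3 is used a second time in step 5.

Steps most likely to fail:

1. Step 6. The pentaphenol may hold the rhodium in non-productive phenoxide complexes, the reaction may stall after the first hydroacylation, propene may insert in the branched sense, or the acyl rhodium hydride may decarbonylate. The fallback sets out from 10 and returns at 14 by organometallic addition and oxidation. Exhaustive O-benzylation of 10 (BnBr, K2CO3, DMF, 60 °C) should give the penta-O-benzyl bis-aldehyde F1. Addition of n-PrMgBr in THF at 0 °C should give the bis(1-hydroxybutyl) compound F2 as a mixture of diastereomers. Dess–Martin oxidation in CH2Cl2 should give the penta-O-benzyl diketone F3. Hydrogenolysis (H2, 10% Pd/C, EtOAc, rt) should then release 14.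

2. Step 5. The formyl-deactivated phenoxide of 3 may trap the quinone methide too slowly, and the liberated amine may promote exchange of the methylene bridge, leading to symmetrical dimers. The fallback sets out from 6 (with 1) and returns at 10, forming the bridge before the rings are deactivated. Heating 6 with a four- to five-fold excess of 1 in dioxane at 90 °C should generate 5-hydroxy-3-methoxy-2-methyl-6-methylidenecyclohexa-2,4-dien-1-one F4 (not isolated). The more nucleophilic, unformylated 1 should trap it to give 2-[(2,6-dihydroxy-4-methoxy-3-methylphenyl)methyl]-4-methylbenzene-1,3,5-triol F5. Two-fold Vilsmeier–Haack formylation of F5 (POCl3, DMF, EtOAc, 0 °C to rt; then H2O) at the single free carbon of each ring, through the bis(dimethyliminium) dichloride F6 (not isolated), should give 10. This fallback also bypasses step 4.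

3. Step 2. Regiocontrol may be lost in the mono-O-methylation, through over-methylation, methylation of an ortho hydroxyl, or C-methylation at the free ring carbon. The fallback sets out from 3 and returns at 4, replacing kinetic mono-alkylation by exhaustive methylation and chelation-directed dealkylation. Excess Me2SO4 with K2CO3 in refluxing acetone should give 2,4,6-trimethoxy-3-methylbenzaldehyde F7. AlCl3 in CH2Cl2 (0 °C to rt) should then cleave only the two methoxy groups ortho to the formyl group through the carbonyl–aluminium chelate, leaving the para methoxy group and giving 4.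

**Further compounds**

F1 | step 6 | penta-O-benzyl ether of 10: 2,4,6-tris(benzyloxy)-3-[[2,6-bis(benzyloxy)-3-formyl-4-methoxy-5-methylphenyl]methyl]-5-methylbenzaldehyde | O=Cc1c(OCc2ccccc2)c(C)c(OCc2ccccc2)c(Cc2c(OCc3ccccc3)c(C)c(OC)c(C=O)c2OCc2ccccc2)c1OCc1ccccc1
F2 | step 6 | penta-O-benzyl bis(1-hydroxybutyl) compound (mixture of diastereomers) | CCCC(O)c1c(OCc2ccccc2)c(C)c(OCc2ccccc2)c(Cc2c(OCc3ccccc3)c(C)c(OC)c(C(O)CCC)c2OCc2ccccc2)c1OCc1ccccc1
F3 | step 6 | penta-O-benzyl ether of 14 | CCCC(=O)c1c(OCc2ccccc2)c(C)c(OCc2ccccc2)c(Cc2c(OCc3ccccc3)c(C)c(OC)c(C(=O)CCC)c2OCc2ccccc2)c1OCc1ccccc1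
F4 | step 5 | 5-hydroxy-3-methoxy-2-methyl-6-methylidenecyclohexa-2,4-dien-1-one | C=C1C(=O)C(C)=C(OC)C=C1O
F5 | step 5 | 2-[(2,6-dihydroxy-4-methoxy-3-methylphenyl)methyl]-4-methylbenzene-1,3,5-triol | Cc1c(O)cc(O)c(Cc2c(O)cc(OC)c(C)c2O)c1O
F6 | step 5 | bis(dimethyliminium) dichloride of 10 | C[N+](C)=Cc1c(O)c(C)c(O)c(Cc2c(O)c(C)c(OC)c(C=[N+](C)C)c2O)c1O.[Cl-].[Cl-]
F7 | step 2 | 2,4,6-trimethoxy-3-methylbenzaldehyde | COc1cc(OC)c(C=O)c(OC)c1C
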